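# Lukianol B by a tethered direct arylation: an aryl ester bridge delivers the C8 aryl ring

## Analysis of the target

Lukianol B (19) is a 1H-pyrrolo[2,1-c][1,4]oxazin-1-one: a pyrrole (N5, C6, C7, C8, C8a) fused along the N5–C8a bond to a six-membered enol lactone (C1=O, O2, C3, C4). C3 bears a 4-hydroxyphenyl ring, C8 a second one and C7 a 4-hydroxy-3-iodophenyl ring; C4 and C6 carry hydrogen. There is no stereocentre, so every question is one of constitution. The enol lactone is an acyl donor that hydroxide, alkoxides, amines and even phenoxides can open. The aryl iodide will not survive zerovalent palladium or a hydride source, and only one of the three phenols is iodinated. The main difficulty is that the rings on the neighbouring carbons C7 and C8 differ only by that iodine, so each must be placed by a reaction with a single possible outcome, and the iodine must arrive after the last palladium step. The plan rests on one feature: C8a (pyrrole C2) carries the carboxyl carbon C1 and the adjacent C8 (pyrrole C3) carries an aryl ring, so an aryl ester of C1 can pass its ring to C8 through a six-membered lactone and can reach no other carbon.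

## Retrosynthetic reasoning

**Phenol oxygens and iodine.** The last bonds cut are the two O–CH3 bonds of iodophenol 18, then the C–I bond of 18, then the O–isopropyl bond of 16. The iodine goes in by electrophilic substitution ortho to the only free hydroxyl of phenol 17. The C7 oxygen is told apart from the other two by an isopropyl ether, which a mild boron Lewis acid cleaves while methyl ethers stay. This places the iodination after all palladium chemistry.

**Enol lactone.** In 16 the C1–O2 bond is cut, giving keto acid 14; the forward step is a cyclodehydration in which the ketone enol attacks the activated carboxyl. A direct acyl transfer from the aryl lactone of 10 to the ketone enolate would be shorter, but it was not relied on. An enol ester is a stronger acyl donor than an aryl ester, so the freed phenoxide next to the new enol lactone would take the acyl group back.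

**Bridge oxygen.** The C8 ring of 14 has hydrogen where lactone 10 has the bridging oxygen. Going backwards, that C–H becomes the C–O triflate of acid 12, and 12 comes from 10 by opening the lactone with aqueous base to dianion 11 and sulfonylating its phenoxide. Hydroxide is chosen for the opening because the carboxylate of 11 cannot close back onto the phenoxide. The ketal of 10 is kept until the triflate is reduced and then hydrolysed in the same flask (13 to 14).

**Key disconnection.** In 10 the bond between pyrrole C3 (C9b) and the benzo carbon C9a is cut, giving the 2-bromo-5-methoxyphenyl ester 9. The cut lies here because this bond closes a six-membered lactone from the C2 carboxyl, so the tether fixes the site; an intermolecular arylation would have to choose between C3 and C5. The methoxy group para to the new bond becomes the 4-oxygen of the C8 ring.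

**Ester.** Ester 9 is cut at the acyl–O bond into acid 7 and the commercial phenol 8. The ketal on the nitrogen side chain is needed at this point; a free ketone would close the enol lactone on carboxyl activation and later expel the bromophenoxide from 9.

**C4 aryl ring.** Acid 7 comes from ester 6, and 6 is cut at the pyrrole C4–aryl bond into bromopyrrole 4 and boronic acid 5. This coupling precedes the introduction of 8, so the molecule never holds two C–Br bonds at once.

**Nitrogen side chain.** Ketal 4 comes from ketone 3, and 3 is cut at the N–CH2 bond into the commercial pyrrole 1 and bromoketone 2. Nitrogen is substituted first for two reasons. An N–H bromopyrrole ester is prone to reductive loss of bromine in the coupling. A free nitrogen would also be a second site of ring closure in the key step.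

## Alternatives that were turned down

**Alternative 1: crossed arylpyruvate coupling with Paal–Knorr closure.**
- Disconnection: the pyrrole C3–C4 bond and both C–N bonds of diester A1, 2-tert-butyl 5-methyl 3-(3-iodo-4-methoxyphenyl)-4-(4-methoxyphenyl)-1H-pyrrole-2,5-dicarboxylate.
- Forward key step: the sodium enolate of methyl 3-(4-methoxyphenyl)-2-oxopropanoate A2 displaces bromide from tert-butyl 3-bromo-3-(3-iodo-4-methoxyphenyl)-2-oxopropanoate A3. NH4OAc then condenses the 1,4-diketone to the pyrrole.
- For: it builds the whole diarylpyrrole in one flask and carries the iodine from the start. The two esters are differentiated, so the tert-butyl ester next to the iodoaryl ring can be removed and decarboxylated. It is clearly shorter than the chosen route and needs no late iodination; on both points it is the stronger plan.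
- Against: arylpyruvate enolates exchange protons and halogen with α-bromo ketoesters. The two symmetrical diketones are therefore expected beside the crossed one, and the three resulting pyrroles differ only by iodine atoms and would be hard to separate.
- Comparison: the chosen route pays with extra steps. In return each aryl ring is attached by a bond-forming event with one possible outcome.

**Alternative 2: anodic closure of the oxazinone at nitrogen.**
- Disconnection: the N5–C4 bond of lukianol B trimethyl ether A4, 7-(3-iodo-4-methoxyphenyl)-3,8-bis(4-methoxyphenyl)-1H-pyrrolo[2,1-c][1,4]oxazin-1-one.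
- Forward key step: anodic oxidation of the pyrrolide of the 1-(4-methoxyphenyl)ethenyl ester A5. The nitrogen-centred radical attacks the terminal alkene carbon in a 6-endo mode, and a second oxidation with proton loss gives the enol lactone.
- For: it would give the permethyl ether of the target in one late step, without a phenacyl halide, a ketal or a late iodination. The 6-endo mode is electronically favoured, because it leaves an aryl- and oxygen-stabilised radical.
- Against: the anisyl rings, the electron-rich diarylpyrrole with its free C5–H, and the enol ester alkene oxidise in the same potential range, and the C–I bond can be reduced at the counter electrode. The closure has no close model on pyrrole esters. The hard part, a regiodefined iodinated diarylpyrrole acid, must already be solved to make A5.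
- Comparison: the chosen key step is a known catalytic cyclization, and it solves the aryl placement itself.

**Alternative 3: glycinate condensation closing the pyrrole at C2–C3.**
- Disconnection: the N–C5 and C2–C3 bonds of ester A6, methyl 4-(3-iodo-4-methoxyphenyl)-3-(4-methoxyphenyl)-1-{[2-(4-methoxyphenyl)-1,3-dioxolan-2-yl]methyl}-1H-pyrrole-2-carboxylate.
- Forward key step: the hydroxymethylene ketone A7 condenses at its formyl carbon with the secondary amine of glycinate A8. NaOCH3 then drives the glycine CH2 onto the aryl ketone with loss of water.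
- For: the deoxybenzoin skeleton of A7 fixes both aryl positions, and the iodine and the nitrogen side chain are present from the start. No palladium is used. It is shorter than the chosen route, and stronger on step count and on iodine placement.
- Against: the ring-closing carbonyl is a vinylogous amide flanked by two aryl rings and is a poor electrophile, and the glycinate CH2 is only weakly acidic. Under methoxide, deformylation of A7 and cleavage of the enaminone compete. The hindered secondary amine A8 condenses slowly.
- Comparison: the chosen route concentrates its risk in one precedented palladium cyclization on a precursor made by standard steps.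

Key step: step 6

Remark: compounds 1, 2, 5 and 8 are taken as commercial; the target has no stereocentre, so no configuration is set anywhere.

## Route

Step 1
Reactants: 1 methyl 4-bromo-1H-pyrrole-2-carboxylate; 2 2-bromo-1-(4-methoxyphenyl)ethanone
Product: 3 methyl 4-bromo-1-[2-(4-methoxyphenyl)-2-oxoethyl]-1H-pyrrole-2-carboxylate
Conditions: K2CO3, acetone, 50 °C
Reagents that add atoms: none
Why: N-alkylation of the acidified pyrrole N–H by a reactive α-bromoketone (SN2); carbonate is too weak to drive the ketone onto the methyl ester, and a near-equimolar amount of 2 limits a second alkylation at the new CH2.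

Step 2
Reactants: 3 methyl 4-bromo-1-[2-(4-methoxyphenyl)-2-oxoethyl]-1H-pyrrole-2-carboxylate
Product: 4 methyl 4-bromo-1-{[2-(4-methoxyphenyl)-1,3-dioxolan-2-yl]methyl}-1H-pyrrole-2-carboxylate
Conditions: ethylene glycol, TsOH·H2O (cat.), toluene, reflux, Dean–Stark
Reagents that add atoms: ethylene glycol, OCCO
Why: Acid-catalysed ketalization with azeotropic removal of water; the deactivated bromopyrrole ester tolerates the acid, and the ketal removes the enolizable ketone from all later basic and activating steps.

Step 3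
Reactants: 4 methyl 4-bromo-1-{[2-(4-methoxyphenyl)-1,3-dioxolan-2-yl]methyl}-1H-pyrrole-2-carboxylate; 5 (4-isopropoxyphenyl)boronic acid
Product: 6 methyl 4-(4-isopropoxyphenyl)-1-{[2-(4-methoxyphenyl)-1,3-dioxolan-2-yl]methyl}-1H-pyrrole-2-carboxylate
Conditions: Pd(PPh3)4 (5 mol %), 2 M aq. Na2CO3, DME, 85 °C
Reagents that add atoms: none
Why: Suzuki–Miyaura coupling at the only C–Br bond; the N-substituent suppresses the reductive debromination to which N–H bromopyrrole esters are prone, and the ketal is stable to aqueous base.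

Step 4
Reactants: 6 methyl 4-(4-isopropoxyphenyl)-1-{[2-(4-methoxyphenyl)-1,3-dioxolan-2-yl]methyl}-1H-pyrrole-2-carboxylate
Product: 7 4-(4-isopropoxyphenyl)-1-{[2-(4-methoxyphenyl)-1,3-dioxolan-2-yl]methyl}-1H-pyrrole-2-carboxylic acid
Conditions: KOH, MeOH/THF/H2O, 60 °C; then 1 M HCl to pH 4, 0 °C
Reagents that add atoms: potassium hydroxide, [K+].[OH-]
Why: Ester saponification; cold acidification only to pH 4 frees the acid and leaves the dioxolane intact.

Step 5
Reactants: 7 4-(4-isopropoxyphenyl)-1-{[2-(4-methoxyphenyl)-1,3-dioxolan-2-yl]methyl}-1H-pyrrole-2-carboxylic acid; 8 2-bromo-5-methoxyphenol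
Product: 9 2-bromo-5-methoxyphenyl 4-(4-isopropoxyphenyl)-1-{[2-(4-methoxyphenyl)-1,3-dioxolan-2-yl]methyl}-1H-pyrrole-2-carboxylate
Conditions: EDC·HCl, DMAP, CH2Cl2, rt
Reagents that add atoms: none
Why: Steglich esterification; the acylpyridinium formed with DMAP acylates the hindered ortho-bromophenol under neutral conditions that spare the ketal.

Step 6
Reactants: 9 2-bromo-5-methoxyphenyl 4-(4-isopropoxyphenyl)-1-{[2-(4-methoxyphenyl)-1,3-dioxolan-2-yl]methyl}-1H-pyrrole-2-carboxylate
Product: 10 1-(4-isopropoxyphenyl)-7-methoxy-3-{[2-(4-methoxyphenyl)-1,3-dioxolan-2-yl]methyl}chromeno[3,4-b]pyrrol-4(3H)-one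
Conditions: Pd(OAc)2 (10 mol %), PPh3 (20 mol %), NaOAc (3 equiv), dry DMA, 125 °C
Reagents that add atoms: none
Why: PPh3 reduces Pd(OAc)2 in the flask to zerovalent palladium, which inserts into the C–Br bond of the ester. Acetate-assisted concerted metalation–deprotonation at the pyrrole C3–H gives a seven-membered diaryl palladacycle, and reductive elimination forms the C9a–C9b bond. The closest known reaction type is the intramolecular direct arylation of 2-halophenyl (hetero)aroates to benzo-fused coumarins. The six-membered lactone is closed at this biaryl bond between two sp2 carbons, and no stereocentre arises. Site selectivity is required and is secured by the tether: only C3 gives a six-membered ring, C5 is out of reach, and nitrogen is blocked by its substituent. The ketal prevents an enolate on the side chain from expelling the bromophenoxide. The ester must rotate into its less populated conformer to bring the aryl ring over C3, hence the high temperature. Anhydrous acetate is a base mild enough to leave the activated aryl ester intact.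

Step 7
Reactants: 10 1-(4-isopropoxyphenyl)-7-methoxy-3-{[2-(4-methoxyphenyl)-1,3-dioxolan-2-yl]methyl}chromeno[3,4-b]pyrrol-4(3H)-one
Product: 12 4-(4-isopropoxyphenyl)-3-(4-methoxy-2-{[(trifluoromethyl)sulfonyl]oxy}phenyl)-1-{[2-(4-methoxyphenyl)-1,3-dioxolan-2-yl]methyl}-1H-pyrrole-2-carboxylic acid, via dipotassium phenolate carboxylate 11 (not isolated)
Conditions: KOH (2.1 equiv), THF/H2O, 50 °C; evaporate; PhNTf2, DMF, 0 °C to rt; then 1 M HCl to pH 4, 0 °C
Reagents that add atoms: potassium hydroxide, [K+].[OH-]; N-phenylbis(trifluoromethanesulfonimide), O=S(=O)(N(c1ccccc1)S(=O)(=O)C(F)(F)F)C(F)(F)F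
Why: Hydroxide opens the activated aryl lactone irreversibly to dianion 11, whose carboxylate cannot re-close; the mild triflating agent then sulfonylates the phenoxide in preference to the carboxylate (lactone saponification followed by phenol triflation).

Step 8
Reactants: 12 4-(4-isopropoxyphenyl)-3-(4-methoxy-2-{[(trifluoromethyl)sulfonyl]oxy}phenyl)-1-{[2-(4-methoxyphenyl)-1,3-dioxolan-2-yl]methyl}-1H-pyrrole-2-carboxylic acid
Product: 14 4-(4-isopropoxyphenyl)-3-(4-methoxyphenyl)-1-[2-(4-methoxyphenyl)-2-oxoethyl]-1H-pyrrole-2-carboxylic acid, via dioxolane acid 13 (not isolated)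
Conditions: Pd(OAc)2 (5 mol %), dppf (6 mol %), HCO2H, Et3N, DMF, 70 °C; then 2 M HCl, THF, rt
Reagents that add atoms: water, O
Why: Palladium-catalysed transfer hydrogenolysis of the aryl triflate (oxidative addition, formate exchange, loss of CO2, C–H reductive elimination) removes the bridge oxygen; aqueous acid then hydrolyses the dioxolane of 13 to the ketone.

Step 9
Reactants: 14 4-(4-isopropoxyphenyl)-3-(4-methoxyphenyl)-1-[2-(4-methoxyphenyl)-2-oxoethyl]-1H-pyrrole-2-carboxylic acid
Product: 16 7-(4-isopropoxyphenyl)-3,8-bis(4-methoxyphenyl)-1H-pyrrolo[2,1-c][1,4]oxazin-1-one, via mixed acetic anhydride 15 (not isolated)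
Conditions: Ac2O, NaOAc, 90 °C
Reagents that add atoms: none
Why: Cyclodehydration: the acid is activated as mixed anhydride 15 and the ketone enol oxygen attacks it in a six-membered mode; attack through carbon would need a four-membered ring, so only the enol lactone can form.

Step 10
Reactants: 16 7-(4-isopropoxyphenyl)-3,8-bis(4-methoxyphenyl)-1H-pyrrolo[2,1-c][1,4]oxazin-1-one
Product: 17 7-(4-hydroxyphenyl)-3,8-bis(4-methoxyphenyl)-1H-pyrrolo[2,1-c][1,4]oxazin-1-one
Conditions: BCl3, CH2Cl2, −78 to 0 °C; then MeOH, H2O
Reagents that add atoms: none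
Why: Lewis-acid dealkylation; BCl3 cleaves the secondary isopropyl ether through chloride attack on the better-stabilised alkyl group and leaves aryl methyl ethers and the enol lactone untouched at low temperature.

Step 11
Reactants: 17 7-(4-hydroxyphenyl)-3,8-bis(4-methoxyphenyl)-1H-pyrrolo[2,1-c][1,4]oxazin-1-one
Product: 18 7-(4-hydroxy-3-iodophenyl)-3,8-bis(4-methoxyphenyl)-1H-pyrrolo[2,1-c][1,4]oxazin-1-one
Conditions: BnMe3N·ICl2 (1.05 equiv), NaHCO3, CH2Cl2/MeOH, rt
Reagents that add atoms: benzyltrimethylammonium dichloroiodate, C[N+](C)(C)Cc1ccccc1.Cl[I-]Cl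
Why: Electrophilic aromatic iodination by a tamed iodine electrophile that reacts with phenols but not with aryl ethers unless a Lewis acid is added; the para position is blocked, so iodine enters ortho to the hydroxyl, and the first iodine deactivates the ring against a second one.

Step 12
Reactants: 18 7-(4-hydroxy-3-iodophenyl)-3,8-bis(4-methoxyphenyl)-1H-pyrrolo[2,1-c][1,4]oxazin-1-one
Product: 19 lukianol B, 7-(4-hydroxy-3-iodophenyl)-3,8-bis(4-hydroxyphenyl)-1H-pyrrolo[2,1-c][1,4]oxazin-1-one
Conditions: BBr3, CH2Cl2, −78 °C to rt; then MeOH, H2O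
Reagents that add atoms: none
Why: BBr3 demethylation of both aryl methyl ethers (bromide attack on the O-methyl group of the borane adduct); the conjugated enol lactone and the aryl iodide should tolerate the Lewis acid at or below room temperature.

## Compound list

1 | methyl 4-bromo-1H-pyrrole-2-carboxylate | COC(=O)c1cc(Br)c[nH]1 | starting material
2 | 2-bromo-1-(4-methoxyphenyl)ethanone | COc1ccc(C(=O)CBr)cc1 | starting material
3 | methyl 4-bromo-1-[2-(4-methoxyphenyl)-2-oxoethyl]-1H-pyrrole-2-carboxylate | COC(=O)c1cc(Br)cn1CC(=O)c1ccc(OC)cc1 | intermediate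
4 | methyl 4-bromo-1-{[2-(4-methoxyphenyl)-1,3-dioxolan-2-yl]methyl}-1H-pyrrole-2-carboxylate | COC(=O)c1cc(Br)cn1CC1(c2ccc(OC)cc2)OCCO1 | intermediate
5 | (4-isopropoxyphenyl)boronic acid | CC(C)Oc1ccc(B(O)O)cc1 | starting material
6 | methyl 4-(4-isopropoxyphenyl)-1-{[2-(4-methoxyphenyl)-1,3-dioxolan-2-yl]methyl}-1H-pyrrole-2-carboxylate | COC(=O)c1cc(-c2ccc(OC(C)C)cc2)cn1CC1(c2ccc(OC)cc2)OCCO1 | intermediate
7 | 4-(4-isopropoxyphenyl)-1-{[2-(4-methoxyphenyl)-1,3-dioxolan-2-yl]methyl}-1H-pyrrole-2-carboxylic acid | OC(=O)c1cc(-c2ccc(OC(C)C)cc2)cn1CC1(c2ccc(OC)cc2)OCCO1 | intermediate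
8 | 2-bromo-5-methoxyphenol | COc1ccc(Br)c(O)c1 | starting material
9 | 2-bromo-5-methoxyphenyl 4-(4-isopropoxyphenyl)-1-{[2-(4-methoxyphenyl)-1,3-dioxolan-2-yl]methyl}-1H-pyrrole-2-carboxylate | COc1ccc(Br)c(OC(=O)c2cc(-c3ccc(OC(C)C)cc3)cn2CC2(c3ccc(OC)cc3)OCCO2)c1 | intermediate
10 | 1-(4-isopropoxyphenyl)-7-methoxy-3-{[2-(4-methoxyphenyl)-1,3-dioxolan-2-yl]methyl}chromeno[3,4-b]pyrrol-4(3H)-one | O=C1Oc2cc(OC)ccc2-c2c1n(CC1(c3ccc(OC)cc3)OCCO1)cc2-c1ccc(OC(C)C)cc1 | intermediate
11 | dipotassium 4-(4-isopropoxyphenyl)-3-(4-methoxy-2-oxidophenyl)-1-{[2-(4-methoxyphenyl)-1,3-dioxolan-2-yl]methyl}-1H-pyrrole-2-carboxylate | [K+].[K+].[O-]C(=O)c1c(-c2ccc(OC)cc2[O-])c(-c2ccc(OC(C)C)cc2)cn1CC1(c2ccc(OC)cc2)OCCO1 | intermediate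
12 | 4-(4-isopropoxyphenyl)-3-(4-methoxy-2-{[(trifluoromethyl)sulfonyl]oxy}phenyl)-1-{[2-(4-methoxyphenyl)-1,3-dioxolan-2-yl]methyl}-1H-pyrrole-2-carboxylic acid | OC(=O)c1c(-c2ccc(OC)cc2OS(=O)(=O)C(F)(F)F)c(-c2ccc(OC(C)C)cc2)cn1CC1(c2ccc(OC)cc2)OCCO1 | intermediate
13 | 4-(4-isopropoxyphenyl)-3-(4-methoxyphenyl)-1-{[2-(4-methoxyphenyl)-1,3-dioxolan-2-yl]methyl}-1H-pyrrole-2-carboxylic acid | OC(=O)c1c(-c2ccc(OC)cc2)c(-c2ccc(OC(C)C)cc2)cn1CC1(c2ccc(OC)cc2)OCCO1 | intermediate
14 | 4-(4-isopropoxyphenyl)-3-(4-methoxyphenyl)-1-[2-(4-methoxyphenyl)-2-oxoethyl]-1H-pyrrole-2-carboxylic acid | OC(=O)c1c(-c2ccc(OC)cc2)c(-c2ccc(OC(C)C)cc2)cn1CC(=O)c1ccc(OC)cc1 | intermediate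
15 | acetic 4-(4-isopropoxyphenyl)-3-(4-methoxyphenyl)-1-[2-(4-methoxyphenyl)-2-oxoethyl]-1H-pyrrole-2-carboxylic anhydride | CC(=O)OC(=O)c1c(-c2ccc(OC)cc2)c(-c2ccc(OC(C)C)cc2)cn1CC(=O)c1ccc(OC)cc1 | intermediate
16 | 7-(4-isopropoxyphenyl)-3,8-bis(4-methoxyphenyl)-1H-pyrrolo[2,1-c][1,4]oxazin-1-one | O=c1oc(-c2ccc(OC)cc2)cn2cc(-c3ccc(OC(C)C)cc3)c(-c3ccc(OC)cc3)c12 | intermediate
17 | 7-(4-hydroxyphenyl)-3,8-bis(4-methoxyphenyl)-1H-pyrrolo[2,1-c][1,4]oxazin-1-one | O=c1oc(-c2ccc(OC)cc2)cn2cc(-c3ccc(O)cc3)c(-c3ccc(OC)cc3)c12 | intermediate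
18 | 7-(4-hydroxy-3-iodophenyl)-3,8-bis(4-methoxyphenyl)-1H-pyrrolo[2,1-c][1,4]oxazin-1-one | O=c1oc(-c2ccc(OC)cc2)cn2cc(-c3ccc(O)c(I)c3)c(-c3ccc(OC)cc3)c12 | intermediate
19 | lukianol B, 7-(4-hydroxy-3-iodophenyl)-3,8-bis(4-hydroxyphenyl)-1H-pyrrolo[2,1-c][1,4]oxazin-1-one | O=c1oc(-c2ccc(O)cc2)cn2cc(-c3ccc(O)c(I)c3)c(-c3ccc(O)cc3)c12 | target

## Step count and risks

Total: 12 steps. Longest linear sequence: 12 steps, from 1 to 19; compounds 2, 5 and 8 enter in steps 1, 3 and 5.

**Step 6 (key step).** The most likely failure is loss of the activated aryl ester (acyl cleavage by acetate or traces of water) or reductive loss of bromine before the palladium reaches the C3–H bond. That bond is flanked by the carbonyl and the C4 aryl ring, and it is reached only from the less populated ester conformer. The fallback gives up the tether and sets out from 6: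
- chlorination at the more reactive C5 with N-chlorosuccinimide should give methyl 5-chloro-4-(4-isopropoxyphenyl)-1-{[2-(4-methoxyphenyl)-1,3-dioxolan-2-yl]methyl}-1H-pyrrole-2-carboxylate F1;
- bromination at the only remaining pyrrole position with N-bromosuccinimide should give the 3-bromo-5-chloro ester F2;
- Suzuki–Miyaura coupling with (4-methoxyphenyl)boronic acid at the C–Br bond should give the 5-chloro-3-(4-methoxyphenyl) ester F3;
- hydrogenolysis of the C–Cl bond (H2, Pd on carbon, Et3N) should give methyl 4-(4-isopropoxyphenyl)-3-(4-methoxyphenyl)-1-{[2-(4-methoxyphenyl)-1,3-dioxolan-2-yl]methyl}-1H-pyrrole-2-carboxylate F4;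
- saponification with KOH followed by aqueous HCl brings the material back to the route at 14.

**Step 7.** The triflating agent may also activate the carboxylate of 11, and the neighbouring phenoxide would then close the lactone again; triflation of the hindered phenoxide may also stay incomplete. The fallback keeps the carboxyl as an ester that the triflating agent cannot activate, and sets out from 10:
- one equivalent of NaOCH3 in THF opens the lactone to sodium 2-[4-(4-isopropoxyphenyl)-2-(methoxycarbonyl)-1-{[2-(4-methoxyphenyl)-1,3-dioxolan-2-yl]methyl}-1H-pyrrol-3-yl]-5-methoxyphenolate F5;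
- PhNTf2 in the same flask converts it into methyl 4-(4-isopropoxyphenyl)-3-(4-methoxy-2-{[(trifluoromethyl)sulfonyl]oxy}phenyl)-1-{[2-(4-methoxyphenyl)-1,3-dioxolan-2-yl]methyl}-1H-pyrrole-2-carboxylate F6;
- reduction as in step 8, without the acid stage, gives the methyl ester F4 described above;
- KOH followed by aqueous HCl returns to the route at 14.

**Step 11.** Iodination may occur at other nucleophilic positions (the pyrrole C6–H, the enol C4–H, an anisyl ring), a second iodine may enter, or methanol may slowly open the enol lactone. The fallback moves the iodination to the open keto acid, where a phenoxide in water is the only site that reacts with I2, and sets out from 14: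
- BCl3 gives 4-(4-hydroxyphenyl)-3-(4-methoxyphenyl)-1-[2-(4-methoxyphenyl)-2-oxoethyl]-1H-pyrrole-2-carboxylic acid F7;
- one equivalent of I2 in a cold aqueous carbonate buffer with THF gives 4-(4-hydroxy-3-iodophenyl)-3-(4-methoxyphenyl)-1-[2-(4-methoxyphenyl)-2-oxoethyl]-1H-pyrrole-2-carboxylic acid F8;
- Ac2O and NaOAc close the enol lactone and acetylate the phenol, giving 4-[3,8-bis(4-methoxyphenyl)-1-oxo-1H-pyrrolo[2,1-c][1,4]oxazin-7-yl]-2-iodophenyl acetate F9;
- BBr3 with a methanolic work-up removes both methyl groups and the acetate and arrives at 19.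

**Step 2.** Ketalization of a donor-substituted aryl ketone may stop short of completion, and the methyl ester may exchange with the glycol; the latter is harmless because it converges in step 4. The fallback inverts the order and sets out from 2. The more electrophilic bromoketone is ketalized first to 2-(bromomethyl)-2-(4-methoxyphenyl)-1,3-dioxolane F10. Pyrrole 1 is then alkylated with F10 under forcing conditions (Cs2CO3, DMF, 110 °C), which returns to the route at 4.

## Further compounds

F1 | step 6 | methyl 5-chloro-4-(4-isopropoxyphenyl)-1-{[2-(4-methoxyphenyl)-1,3-dioxolan-2-yl]methyl}-1H-pyrrole-2-carboxylate | COC(=O)c1cc(-c2ccc(OC(C)C)cc2)c(Cl)n1CC1(c2ccc(OC)cc2)OCCO1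
F2 | step 6 | methyl 3-bromo-5-chloro-4-(4-isopropoxyphenyl)-1-{[2-(4-methoxyphenyl)-1,3-dioxolan-2-yl]methyl}-1H-pyrrole-2-carboxylate | COC(=O)c1c(Br)c(-c2ccc(OC(C)C)cc2)c(Cl)n1CC1(c2ccc(OC)cc2)OCCO1
F3 | step 6 | methyl 5-chloro-4-(4-isopropoxyphenyl)-3-(4-methoxyphenyl)-1-{[2-(4-methoxyphenyl)-1,3-dioxolan-2-yl]methyl}-1H-pyrrole-2-carboxylate | COC(=O)c1c(-c2ccc(OC)cc2)c(-c2ccc(OC(C)C)cc2)c(Cl)n1CC1(c2ccc(OC)cc2)OCCO1
F4 | step 6 | methyl 4-(4-isopropoxyphenyl)-3-(4-methoxyphenyl)-1-{[2-(4-methoxyphenyl)-1,3-dioxolan-2-yl]methyl}-1H-pyrrole-2-carboxylate | COC(=O)c1c(-c2ccc(OC)cc2)c(-c2ccc(OC(C)C)cc2)cn1CC1(c2ccc(OC)cc2)OCCO1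
F5 | step 7 | sodium 2-[4-(4-isopropoxyphenyl)-2-(methoxycarbonyl)-1-{[2-(4-methoxyphenyl)-1,3-dioxolan-2-yl]methyl}-1H-pyrrol-3-yl]-5-methoxyphenolate | [Na+].[O-]c1cc(OC)ccc1-c1c(C(=O)OC)n(CC2(c3ccc(OC)cc3)OCCO2)cc1-c1ccc(OC(C)C)cc1
F6 | step 7 | methyl 4-(4-isopropoxyphenyl)-3-(4-methoxy-2-{[(trifluoromethyl)sulfonyl]oxy}phenyl)-1-{[2-(4-methoxyphenyl)-1,3-dioxolan-2-yl]methyl}-1H-pyrrole-2-carboxylate | COC(=O)c1c(-c2ccc(OC)cc2OS(=O)(=O)C(F)(F)F)c(-c2ccc(OC(C)C)cc2)cn1CC1(c2ccc(OC)cc2)OCCO1
F7 | step 11 | 4-(4-hydroxyphenyl)-3-(4-methoxyphenyl)-1-[2-(4-methoxyphenyl)-2-oxoethyl]-1H-pyrrole-2-carboxylic acid | OC(=O)c1c(-c2ccc(OC)cc2)c(-c2ccc(O)cc2)cn1CC(=O)c1ccc(OC)cc1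
F8 | step 11 | 4-(4-hydroxy-3-iodophenyl)-3-(4-methoxyphenyl)-1-[2-(4-methoxyphenyl)-2-oxoethyl]-1H-pyrrole-2-carboxylic acid | OC(=O)c1c(-c2ccc(OC)cc2)c(-c2ccc(O)c(I)c2)cn1CC(=O)c1ccc(OC)cc1
F9 | step 11 | 4-[3,8-bis(4-methoxyphenyl)-1-oxo-1H-pyrrolo[2,1-c][1,4]oxazin-7-yl]-2-iodophenyl acetate | CC(=O)Oc1ccc(-c2cn3cc(-c4ccc(OC)cc4)oc(=O)c3c2-c2ccc(OC)cc2)cc1I
F10 | step 2 | 2-(bromomethyl)-2-(4-methoxyphenyl)-1,3-dioxolane | COc1ccc(C2(CBr)OCCO2)cc1
A1 | alternative 1 | 2-tert-butyl 5-methyl 3-(3-iodo-4-methoxyphenyl)-4-(4-methoxyphenyl)-1H-pyrrole-2,5-dicarboxylate | COC(=O)c1[nH]c(C(=O)OC(C)(C)C)c(-c2ccc(OC)c(I)c2)c1-c1ccc(OC)cc1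
A2 | alternative 1 | methyl 3-(4-methoxyphenyl)-2-oxopropanoate | COC(=O)C(=O)Cc1ccc(OC)cc1
A3 | alternative 1 | tert-butyl 3-bromo-3-(3-iodo-4-methoxyphenyl)-2-oxopropanoate (racemic) | COc1ccc(C(Br)C(=O)C(=O)OC(C)(C)C)cc1I
A4 | alternative 2 | 7-(3-iodo-4-methoxyphenyl)-3,8-bis(4-methoxyphenyl)-1H-pyrrolo[2,1-c][1,4]oxazin-1-one (lukianol B trimethyl ether) | O=c1oc(-c2ccc(OC)cc2)cn2cc(-c3ccc(OC)c(I)c3)c(-c3ccc(OC)cc3)c12
A5 | alternative 2 | 1-(4-methoxyphenyl)ethenyl 4-(3-iodo-4-methoxyphenyl)-3-(4-methoxyphenyl)-1H-pyrrole-2-carboxylate | C=C(OC(=O)c1[nH]cc(-c2ccc(OC)c(I)c2)c1-c1ccc(OC)cc1)c1ccc(OC)cc1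
A6 | alternative 3 | methyl 4-(3-iodo-4-methoxyphenyl)-3-(4-methoxyphenyl)-1-{[2-(4-methoxyphenyl)-1,3-dioxolan-2-yl]methyl}-1H-pyrrole-2-carboxylate | COC(=O)c1c(-c2ccc(OC)cc2)c(-c2ccc(OC)c(I)c2)cn1CC1(c2ccc(OC)cc2)OCCO1
A7 | alternative 3 | 3-hydroxy-2-(3-iodo-4-methoxyphenyl)-1-(4-methoxyphenyl)prop-2-en-1-one | COc1ccc(C(=O)C(=CO)c2ccc(OC)c(I)c2)cc1
A8 | alternative 3 | methyl N-{[2-(4-methoxyphenyl)-1,3-dioxolan-2-yl]methyl}glycinate | COC(=O)CNCC1(c2ccc(OC)cc2)OCCO1
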